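**Retrosynthetic overview**
1. Side chain last: Negishi methylation of a (Z)-β-iodo enone ⇐ anti-hydroiodination of an ynone ⇐ ketal-masked alkyne carried from the fragment stage.
2. Ring diene ⇐ Pd/formate reduction of a dienyl triflate ⇐ 2-methylcyclohex-2-enone; quaternary C1 ⇐ C-methylation anti to the C6 substituent.
3. Carbocycle (key ring closure) ⇐ amine-catalysed Michael addition of pyranonyl ketone 9 to enynal 17, then intramolecular aldol condensation.
4. 9 ⇐ γ-pyranone 5 (from β-keto ester 1) + Weinreb amide 8; 17 ⇐ Sonogashira coupling of iodo-alcohol 15 with alkyne 12.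
5. Ring order: pyranone (steps 2–3) → dioxolane protecting ring (step 6) → cyclohexenone (step 11).

In step 11 whichever pseudo-enantiomer of the primary amine delivers the (6R) adduct drawn is used.

Ring locants below: C1 = carbon bearing the pyranone, C6 = carbon bearing the side chain.

**Step 1**
Reactants: 1 methyl 2-methyl-3-oxopentanoate; 2 N-methoxy-N-methylacetamide
Product: 3 methyl 2,4-dimethyl-3,5-dioxohexanoate
Conditions: 1 (2 equiv), NaH, THF, 0 °C; n-BuLi, 0 °C; then 2, −78 → 0 °C; 1 M HCl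
Reagents that add atoms: none
Why: Weiler dianion γ-acylation (Claisen type), in which the more reactive C4 carbanion attacks the Weinreb amide; the new centres are enolisable and of no consequence.

**Step 2**
Reactants: 3 methyl 2,4-dimethyl-3,5-dioxohexanoate
Product: 4 4-hydroxy-3,5,6-trimethyl-2H-pyran-2-one
Conditions: DBU, toluene, 80 °C; then 1 M HCl
Reagents that add atoms: none
Why: Base-mediated enol-lactonisation of the δ-keto ester closes the 2-pyranone with loss of methanol.

**Step 3**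
Reactants: 4 4-hydroxy-3,5,6-trimethyl-2H-pyran-2-one
Product: 5 2-methoxy-3,5,6-trimethyl-4H-pyran-4-one
Conditions: MeOTf, CH2Cl2, rt; aq. NaHCO3 wash
Reagents that add atoms: methyl trifluoromethanesulfonate COS(=O)(=O)C(F)(F)F
Why: Beak-type regioselective O-methylation, in which the neutral hydroxypyranone is alkylated on the lactone carbonyl oxygen and proton loss gives the 2-methoxy-4-pyranone.

**Step 4**
Reactants: 6 propanoyl chloride; 7 N,O-dimethylhydroxylamine hydrochloride
Product: 8 N-methoxy-N-methylpropanamide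
Conditions: Et3N (2.2 equiv), CH2Cl2, 0 °C → rt
Reagents that add atoms: none
Why: Simple N-acylation gives the Weinreb amide.

**Step 5**
Reactants: 5 2-methoxy-3,5,6-trimethyl-4H-pyran-4-one; 8 N-methoxy-N-methylpropanamide
Product: 9 2-methoxy-3,5-dimethyl-6-(2-oxobutyl)-4H-pyran-4-one
Conditions: LiHMDS, THF, −78 °C; then 8, −78 → −40 °C; AcOH quench
Reagents that add atoms: none
Why: Vinylogous enolate acylation; only the 6-methyl group is conjugated to the pyranone carbonyl, and the chelated Weinreb adduct prevents over-addition.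

**Step 6**
Reactants: 10 4-(trimethylsilyl)but-3-yn-2-one
Product: 11 2-methyl-2-[(trimethylsilyl)ethynyl]-1,3-dioxolane
Conditions: ethylene glycol, TsOH·H2O (cat.), benzene, reflux, Dean–Stark
Reagents that add atoms: ethane-1,2-diol OCCO
Why: Acid-catalysed ketalisation; the silyl cap suppresses oxa-Michael addition to the ynone.

**Step 7**
Reactants: 11 2-methyl-2-[(trimethylsilyl)ethynyl]-1,3-dioxolane
Product: 12 2-ethynyl-2-methyl-1,3-dioxolane
Conditions: K2CO3 (cat.), MeOH, rt
Reagents that add atoms: none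
Why: Methanolysis of the C(sp)–Si bond (protodesilylation).

**Step 8**
Reactants: 13 prop-2-yn-1-ol
Product: 15 (E)-3-iodo-2-methylprop-2-en-1-ol, via alkenyl(dimethyl)alane 14 (not isolated)
Conditions: AlMe3 (3 equiv), Cp2ZrCl2 (0.25 equiv), CH2Cl2, 0 °C → rt; then I2, THF, −30 → 0 °C; aq. K2CO3
Reagents that add atoms: trimethylaluminium C[Al](C)C; iodine II
Why: Negishi Zr-catalysed syn-carboalumination puts methyl on the internal carbon, and iododealumination with retention gives the E-vinyl iodide.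

**Step 9**
Reactants: 15 (E)-3-iodo-2-methylprop-2-en-1-ol; 12 2-ethynyl-2-methyl-1,3-dioxolane
Product: 16 (2E)-2-methyl-5-(2-methyl-1,3-dioxolan-2-yl)pent-2-en-4-yn-1-ol
Conditions: PdCl2(PPh3)2 (2 mol%), CuI (4 mol%), Et3N, THF, rt
Reagents that add atoms: none
Why: Sonogashira coupling with retention of the E geometry.

**Step 10**
Reactants: 16 (2E)-2-methyl-5-(2-methyl-1,3-dioxolan-2-yl)pent-2-en-4-yn-1-ol
Product: 17 (2E)-2-methyl-5-(2-methyl-1,3-dioxolan-2-yl)pent-2-en-4-ynal
Conditions: MnO2, CH2Cl2, rt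
Reagents that add atoms: none
Why: Chemoselective oxidation of the allylic alcohol to the enal.

**Step 11 (key ring closure)**
Reactants: 9 2-methoxy-3,5-dimethyl-6-(2-oxobutyl)-4H-pyran-4-one; 17 (2E)-2-methyl-5-(2-methyl-1,3-dioxolan-2-yl)pent-2-en-4-ynal
Product: 20 2-{(6R)-3,5-dimethyl-6-[(2-methyl-1,3-dioxolan-2-yl)ethynyl]-2-oxocyclohex-3-en-1-yl}-6-methoxy-3,5-dimethyl-4H-pyran-4-one (C1/C5 epimer mixture), via keto-aldehyde Michael adduct 18 (not isolated), via β-hydroxy ketone 19 (not isolated)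
Conditions: 9-amino-9-deoxy-epi-quinidine or 9-amino-9-deoxy-epi-quinine (20 mol%, the pseudo-enantiomer that gives (6R)-20), 2-fluorobenzoic acid (40 mol%), toluene, 0 °C → rt; then CSA (30 mol%), 60 °C, Ar
Reagents that add atoms: none
Why: Iminium-catalysed Michael addition (a primary cinchona amine tolerates the α-branched enal; the enol of 9 adds to the β-carbon on the open iminium face and fixes C6, the 1,6-position being blocked by the ketal carbon) followed by 6-(enolendo)-exo-trig intramolecular aldol condensation of the ethyl-ketone CH2 onto the aldehyde, the only six-membered closure available; C1 and C5 form as mixtures, but C1 is reset in step 12 and C5 is destroyed in step 13.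

**Step 12**
Reactants: 20 cyclohexenone from step 11
Product: 21 2-{(1S,6S)-1,3,5-trimethyl-6-[(2-methyl-1,3-dioxolan-2-yl)ethynyl]-2-oxocyclohex-3-en-1-yl}-6-methoxy-3,5-dimethyl-4H-pyran-4-one (C5 epimer mixture)
Conditions: K2CO3 (3 equiv), MeI (5 equiv), acetone, rt, Ar (20 is used at once; it is an air-sensitive dihydrophenol-type ketone)
Reagents that add atoms: iodomethane CI
Why: C-alkylation of the doubly stabilised enolate; A(1,2) strain with the pyranone forces the C6 alkynyl group pseudo-axial, so MeI enters the opposite face and the methyl ends trans, the pyranone cis, to the C6 substituent (1S).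

**Step 13**
Reactants: 21 methylated enone
Product: 22 (5S,6S)-6-(6-methoxy-3,5-dimethyl-4-oxo-4H-pyran-2-yl)-2,4,6-trimethyl-5-[(2-methyl-1,3-dioxolan-2-yl)ethynyl]cyclohexa-1,3-dien-1-yl trifluoromethanesulfonate
Conditions: KHMDS, THF, −78 → −40 °C; PhNTf2, −78 → 0 °C; aq. NH4Cl
Reagents that add atoms: N-phenylbis(trifluoromethanesulfonimide) O=S(=O)(N(c1ccccc1)S(=O)(=O)C(F)(F)F)C(F)(F)F
Why: With C1 quaternary the only enolisable site is the γ-hydrogen at C5, so the linear dienolate forms and O-triflation gives the 1,3-dienyl triflate; both C5 epimers converge.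

**Step 14**
Reactants: 22 dienyl triflate
Product: 23 6-methoxy-3,5-dimethyl-2-{(1S,6S)-1,3,5-trimethyl-6-[(2-methyl-1,3-dioxolan-2-yl)ethynyl]cyclohexa-2,4-dien-1-yl}-4H-pyran-4-one
Conditions: Pd(OAc)2 (10 mol%), PPh3 (20 mol%), n-Bu3N, HCO2H, DMF, 60 °C, dark
Reagents that add atoms: none
Why: Cacchi Pd-catalysed formate reduction of the alkenyl triflate (oxidative addition, formate decarboxylation, C–H reductive elimination) leaves the diene in place; the hindered internal alkyne is not hydropalladated.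

**Step 15**
Reactants: 23 diene ketal
Product: 24 6-methoxy-3,5-dimethyl-2-[(1S,6S)-1,3,5-trimethyl-6-(3-oxobut-1-yn-1-yl)cyclohexa-2,4-dien-1-yl]-4H-pyran-4-one
Conditions: TsOH·H2O (0.3 equiv), acetone/H2O 10:1, 50 °C, dark
Reagents that add atoms: water O
Why: Acid hydrolysis of the ketal; alkynyl ketals hydrolyse slowly, which is why it survived step 11 and needs these more forcing aqueous conditions.

**Step 16**
Reactants: 24 ynone
Product: 25 2-{(1S,6R)-6-[(1Z)-1-iodo-3-oxobut-1-en-1-yl]-1,3,5-trimethylcyclohexa-2,4-dien-1-yl}-6-methoxy-3,5-dimethyl-4H-pyran-4-one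
Conditions: NaI (3 equiv), AcOH, rt, dark
Reagents that add atoms: sodium iodide [Na+].[I-]
Why: Conjugate anti-hydroiodination of the ynone gives the (Z)-β-iodo enone, with iodine cis to the acetyl group and the ring carbon trans to it.

**Step 17**
Reactants: 25 (Z)-β-iodo enone
Product: 26 6-methoxy-3,5-dimethyl-2-{(1S,6S)-1,3,5-trimethyl-6-[(2E)-4-oxopent-2-en-2-yl]cyclohexa-2,4-dien-1-yl}-4H-pyran-4-one (target)
Conditions: MeZnCl (2 equiv), Pd(PPh3)4 (5 mol%), THF, 0 °C → rt, dark
Reagents that add atoms: methylzinc chloride C[Zn]Cl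
Why: Negishi cross-coupling with retention of alkene geometry replaces iodine by methyl and gives the E-enone without base, so the γ-acidic C6–H is not epimerised.

**Compound list**
1 | methyl 2-methyl-3-oxopentanoate | CCC(=O)C(C)C(=O)OC | starting material
2 | N-methoxy-N-methylacetamide | CC(=O)N(C)OC | starting material
3 | methyl 2,4-dimethyl-3,5-dioxohexanoate | CC(=O)C(C)C(=O)C(C)C(=O)OC | intermediate
4 | 4-hydroxy-3,5,6-trimethyl-2H-pyran-2-one | CC1=C(C)C(O)=C(C)C(=O)O1 | intermediate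
5 | 2-methoxy-3,5,6-trimethyl-4H-pyran-4-one | COc1oc(C)c(C)c(=O)c1C | intermediate
6 | propanoyl chloride | CCC(=O)Cl | starting material
7 | N,O-dimethylhydroxylamine hydrochloride | CNOC.Cl | starting material
8 | N-methoxy-N-methylpropanamide | CCC(=O)N(C)OC | intermediate
9 | 2-methoxy-3,5-dimethyl-6-(2-oxobutyl)-4H-pyran-4-one | CCC(=O)Cc1oc(OC)c(C)c(=O)c1C | intermediate
10 | 4-(trimethylsilyl)but-3-yn-2-one | CC(=O)C#C[Si](C)(C)C | starting material
11 | 2-methyl-2-[(trimethylsilyl)ethynyl]-1,3-dioxolane | CC1(C#C[Si](C)(C)C)OCCO1 | intermediate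
12 | 2-ethynyl-2-methyl-1,3-dioxolane | CC1(C#C)OCCO1 | intermediate
13 | prop-2-yn-1-ol | OCC#C | starting material
14 | (E)-alkenyl(dimethyl)alane, O-aluminated | C[Al](C)OC/C(C)=C/[Al](C)C | intermediate (not isolated)
15 | (E)-3-iodo-2-methylprop-2-en-1-ol | OC/C(C)=C/I | intermediate
16 | (2E)-2-methyl-5-(2-methyl-1,3-dioxolan-2-yl)pent-2-en-4-yn-1-ol | OC/C(C)=C/C#CC1(C)OCCO1 | intermediate
17 | (2E)-2-methyl-5-(2-methyl-1,3-dioxolan-2-yl)pent-2-en-4-ynal | O=C/C(C)=C/C#CC1(C)OCCO1 | intermediate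
18 | (3R)-4-(6-methoxy-3,5-dimethyl-4-oxo-4H-pyran-2-yl)-2-methyl-3-[(2-methyl-1,3-dioxolan-2-yl)ethynyl]-5-oxoheptanal | CCC(=O)C(c1oc(OC)c(C)c(=O)c1C)[C@H](C#CC2(C)OCCO2)C(C)C=O | intermediate (not isolated)
19 | 2-{(6R)-4-hydroxy-3,5-dimethyl-6-[(2-methyl-1,3-dioxolan-2-yl)ethynyl]-2-oxocyclohexyl}-6-methoxy-3,5-dimethyl-4H-pyran-4-one | COc1oc(C2C(=O)C(C)C(O)C(C)[C@H]2C#CC3(C)OCCO3)c(C)c(=O)c1C | intermediate (not isolated)
20 | 2-{(6R)-3,5-dimethyl-6-[(2-methyl-1,3-dioxolan-2-yl)ethynyl]-2-oxocyclohex-3-en-1-yl}-6-methoxy-3,5-dimethyl-4H-pyran-4-one | COc1oc(C2C(=O)C(C)=CC(C)[C@H]2C#CC3(C)OCCO3)c(C)c(=O)c1C | intermediate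
21 | 2-{(1S,6S)-1,3,5-trimethyl-6-[(2-methyl-1,3-dioxolan-2-yl)ethynyl]-2-oxocyclohex-3-en-1-yl}-6-methoxy-3,5-dimethyl-4H-pyran-4-one | COc1oc([C@@]2(C)C(=O)C(C)=CC(C)[C@H]2C#CC3(C)OCCO3)c(C)c(=O)c1C | intermediate
22 | (5S,6S)-6-(6-methoxy-3,5-dimethyl-4-oxo-4H-pyran-2-yl)-2,4,6-trimethyl-5-[(2-methyl-1,3-dioxolan-2-yl)ethynyl]cyclohexa-1,3-dien-1-yl trifluoromethanesulfonate | COc1oc([C@@]2(C)C(OS(=O)(=O)C(F)(F)F)=C(C)C=C(C)[C@H]2C#CC3(C)OCCO3)c(C)c(=O)c1C | intermediate
23 | 6-methoxy-3,5-dimethyl-2-{(1S,6S)-1,3,5-trimethyl-6-[(2-methyl-1,3-dioxolan-2-yl)ethynyl]cyclohexa-2,4-dien-1-yl}-4H-pyran-4-one | COc1oc([C@@]2(C)C=C(C)C=C(C)[C@H]2C#CC3(C)OCCO3)c(C)c(=O)c1C | intermediate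
24 | 6-methoxy-3,5-dimethyl-2-[(1S,6S)-1,3,5-trimethyl-6-(3-oxobut-1-yn-1-yl)cyclohexa-2,4-dien-1-yl]-4H-pyran-4-one | COc1oc([C@@]2(C)C=C(C)C=C(C)[C@H]2C#CC(C)=O)c(C)c(=O)c1C | intermediate
25 | 2-{(1S,6R)-6-[(1Z)-1-iodo-3-oxobut-1-en-1-yl]-1,3,5-trimethylcyclohexa-2,4-dien-1-yl}-6-methoxy-3,5-dimethyl-4H-pyran-4-one | COc1oc([C@@]2(C)C=C(C)C=C(C)[C@H]2/C(I)=C/C(C)=O)c(C)c(=O)c1C | intermediate
26 | 6-methoxy-3,5-dimethyl-2-{(1S,6S)-1,3,5-trimethyl-6-[(2E)-4-oxopent-2-en-2-yl]cyclohexa-2,4-dien-1-yl}-4H-pyran-4-one | COc1oc([C@@]2(C)C=C(C)C=C(C)[C@H]2/C(C)=C/C(C)=O)c(C)c(=O)c1C | target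

**Totals**
Total step count: 17.
Longest linear sequence: 11 steps (1→2→3→5→11→12→13→14→15→16→17; the alkyne branch 6→7→9→10→11→…→17 is equally long).

**Three steps most likely to fail**

Step 11 (Michael/aldol annulation). Risks are sluggish iminium formation from the α-branched enynal and competing 1,2-addition (Knoevenagel, then 2H-pyran formation). The fallback sets out from 9 and 12 and reverses the bond order and polarity. Alkyne 12 is formylated (n-BuLi, then DMF, THF, −78 °C) to 3-(2-methyl-1,3-dioxolan-2-yl)prop-2-ynal F1. Knoevenagel condensation of 9 with F1 (piperidine/AcOH, CH2Cl2, 0 °C) gives the alkylidene ketone F2, which cannot undergo oxa-6π closure because the β-substituent is an alkyne. Enamine-catalysed Michael addition of propanal with (S)-α,α-diphenylprolinol trimethylsilyl ether (same topicity as the nitroalkene additions, which gives the required C6 configuration) then gives keto-aldehyde 18 as its syn diastereomer. CSA closes it through 19, and the route is rejoined at 20.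

Step 12 (C-methylation). Risks are O-alkylation at the hindered carbon and lower facial selectivity for the 5,6-trans epimer, whose pseudo-axial C5 methyl shields the other face. The fallback sets out from 9 and makes the quaternary centre in the conjugate addition instead. Ketone 9 is C-methylated while still unhindered (NaH, MeI, THF, 0 °C) to 2-methoxy-3,5-dimethyl-6-(3-oxopentan-2-yl)-4H-pyran-4-one F3. F3 and 17 under the step-11 conditions (with the amine pseudo-enantiomer that furnishes the drawn configuration) give the quaternary keto-aldehyde F4, which closes through the hydroxy ketone F5. C1 epimers are separated by chromatography, and the route is rejoined at 21.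

Step 13 (γ-enolisation/triflation). The risk is slow removal of the hindered tertiary C5–H. The fallback sets out from 21 and removes the carbonyl oxygen by reduction/elimination. Luche reduction (NaBH4, CeCl3·7H2O, MeOH, −40 °C) gives the allylic alcohol F6. Burgess reagent (benzene, 50 °C) then effects 1,4-dehydration; 1,2-elimination is impossible because C1 has no hydrogen and C3 is sp2. This gives diene 23 directly, bypassing 22.

**Further compounds**
F1 | step 11 | 3-(2-methyl-1,3-dioxolan-2-yl)prop-2-ynal | O=CC#CC1(C)OCCO1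
F2 | step 11 | 2-methoxy-3,5-dimethyl-6-[1-(2-methyl-1,3-dioxolan-2-yl)-5-oxohept-3-en-1-yn-4-yl]-4H-pyran-4-one (E/Z mixture) | CCC(=O)C(=CC#CC1(C)OCCO1)c1oc(OC)c(C)c(=O)c1C
F3 | step 12 | 2-methoxy-3,5-dimethyl-6-(3-oxopentan-2-yl)-4H-pyran-4-one | CCC(=O)C(C)c1oc(OC)c(C)c(=O)c1C
F4 | step 12 | (3S)-4-(6-methoxy-3,5-dimethyl-4-oxo-4H-pyran-2-yl)-2,4-dimethyl-3-[(2-methyl-1,3-dioxolan-2-yl)ethynyl]-5-oxoheptanal | CCC(=O)C(C)(c1oc(OC)c(C)c(=O)c1C)[C@H](C#CC2(C)OCCO2)C(C)C=O
F5 | step 12 | 2-{4-hydroxy-1,3,5-trimethyl-6-[(2-methyl-1,3-dioxolan-2-yl)ethynyl]-2-oxocyclohexyl}-6-methoxy-3,5-dimethyl-4H-pyran-4-one (C6 as in 20) | COc1oc(C2(C)C(=O)C(C)C(O)C(C)[C@H]2C#CC3(C)OCCO3)c(C)c(=O)c1C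
F6 | step 13 | 2-{(1R,6S)-2-hydroxy-1,3,5-trimethyl-6-[(2-methyl-1,3-dioxolan-2-yl)ethynyl]cyclohex-3-en-1-yl}-6-methoxy-3,5-dimethyl-4H-pyran-4-one | COc1oc([C@@]2(C)C(O)C(C)=CC(C)[C@H]2C#CC3(C)OCCO3)c(C)c(=O)c1C
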